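The runs were generated by integration from invented constants; noise was put on by code.

You want to know which flask holds the most target at 8.0 min, counted as percent of its own charge, and how much.

| setting | Saturday's | Tuesday's | zeta | epsilon | alpha | gamma |
|---|---|---|---|---|---|---|
| solid substrate | 16 mM | 31 mM | 35 mM | 50 mM | 20 mM | 25 mM |
| remark | run made earlier | run made earlier |  |  |  |  |
| time |  |  | 8.0 min | 8.0 min | 8.0 min | 8.0 min |

| run | time / min | target / % | solid substrate / % |
|---|---|---|---|
| Saturday's | 0.500 | 0 | 90.9 |
| Saturday's | 1.00 | 1.0 | 82.7 |
| Saturday's | 1.50 | 0.5 | 73.7 |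
| Saturday's | 2.50 | 1.3 | 59.4 |
| Saturday's | 3.00 | 1.8 | 53.1 |
| Saturday's | 4.00 | 2.9 | 40.2 |
| Tuesday's | 0.333 | 0.4 | 97.3 |
| Tuesday's | 0.500 | 0 | 95.6 |
| Tuesday's | 0.667 | 0 | 93.7 |
| Tuesday's | 1.00 | 0.2 | 91.0 |
| Tuesday's | 1.50 | 0.6 | 87.0 |
| Tuesday's | 2.50 | 0.4 | 78.9 |
| Tuesday's | 4.00 | 1.6 | 69.5 |

(scatter of a reading: 0.3 percentage points)

- the flasks by amount of target, in percent of the solid substrate charged, highest first, at 8.0 min (zeta / epsilon / alpha / gamma)
- the amount of target, in percent of the solid substrate charged of the flask you put first, at 8.0 min
- the amount of target, in percent of the solid substrate charged of the flask you put last, at 8.0 min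

- given per volume of solution although it is solid: solid substrate
- the analysis behind the earlier runs scatters by 0.3 percentage points, standard deviation
- at the start none of the solid substrate is in solution
- what has only dissolved of solid substrate counts as not reacted

Read the runs in mM, not percent, and go down the rates from fastest to slowest. Solid leaves at the start at 2.91 mM min⁻¹ in Saturday's run and 2.73 mM min⁻¹ in Tuesday's, although Tuesday's charge is twice Saturday's. By 4.00 min the two have lost about the same amount of solid:

9.57 mM and 9.45 mM

So in these two runs this crawl into solution does not follow the charge. In Saturday's run it has slowed to 2.05 mM min⁻¹. Held at that pace, it removes 17.8 mM by 8.0 min, less than alpha's charge, which is the smallest. I therefore expect solid in every flask at that time.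

The next rung down is target, which in Saturday's run gains 0.116 mM min⁻¹ on average up to 4.00 min. Carry its concentration at 4.00 min, charge times percent, as one number for both charges:

[target] = 0.464 mM in Saturday's run, 0.496 mM in Tuesday's

If that holds at 8.0 min, percent is [target] divided by the charge, which gives the order from the smallest charge up. In Saturday's late readings target doubles in about 1.30 min. Carrying that forward is my own reckoning:

[target] at 8.0 min = 3.94 mM, so alpha 19.7% and epsilon 7.88%

The forecast gives the same order, alpha > gamma > zeta > epsilon, but lower numbers: 8.2% and 3.3%, from 1.65 mM of target “regardless of charge”.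

The flask gives alpha > gamma > zeta > epsilon, with alpha at 28.7% and epsilon at 11.5%.

    2 starting material → homo dimer (k = 0.0451 M⁻¹ s⁻¹)
    starting material + target → 2 target (k = 1.03 M⁻¹ s⁻¹)
    target ⇌ isomer of the product (K = 0.240, k = 6.30 × 10⁻⁴ s⁻¹)
    starting material → target (k = 2.18 × 10⁻⁴ s⁻¹)
    solid substrate ⇌ starting material, rate k5*(cs5 - [starting material]) while solid is left; crystals form when [starting material] > cs5 (solubility = 23.0 mM, k = 0.00219 s⁻¹)

That is 5.73 mM of target in alpha and 5.73 mM in epsilon. In alpha at 8.00 min, target is made 17.8 times faster than it is used up, each step taken net. Dividing the carried 0.464 mM by alpha's charge gives 2.32%, and alpha holds 2.30% at 4.00 min. Dividing it by epsilon's charge gives 0.928%, and epsilon holds 0.920% at 4.00 min.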